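**Retrosynthetic overview**

1. The structural feature the route rests on is C4, the tertiary carbinol carbon carrying the isopropyl group, together with its two arms C3–C2–C1(CH3) and C5–C6. This is the carbinol carbon of (S)-terpinen-4-ol with the cyclohexene opened at its C=C bond, and the terpene supplies ten of the fifteen skeletal carbons and the C4 configuration.
2. Cyclopentane ring C1–C2–C3–C4–C5 (formed first): ozonolysis of the silylated terpene, then amine-catalysed aldol condensation that joins the aldehyde α-carbon C5 to the methyl-ketone carbon C1.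
3. Cycloheptane ring C1–C10–C9–C8–C7–C6–C5 (formed second): conjugate allylation at C1, methallyl addition to the C6 aldehyde, ring-closing metathesis to the C8=C9 alkene.
4. 8β,9α-Diol: 6α-hydroxyl-directed epoxidation of C8=C9 from the α face, then acid-catalysed opening by water at C8 with inversion, with O6 already acylated.
5. End game: removal of the triethylsilyl group from O4 and of the benzyl group from the phenol.

Key step: step 3

Remark on conventions: C1–C10 are the daucane locants used in the overview (C1 quaternary C–CH3, C4 C(OH)iPr, C5 ring-fusion CH, C6 CH–OAr, C8 C(OH)CH3, C9 CHOH); β is the face of the C1 methyl group in the bicycle, α the opposite face.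
Remark on materials: (S)-(+)-terpinen-4-ol is assumed to be available in high enantiomeric purity; the two allylic Grignard reagents and 4-(benzyloxy)benzoyl chloride are bought as such.

**Route**

Step 1
Reactants: 1 (S)-(+)-terpinen-4-ol
Product: 2 triethyl{[(1S)-4-methyl-1-(propan-2-yl)cyclohex-3-en-1-yl]oxy}silane
Conditions: TESOTf, 2,6-lutidine, CH2Cl2, −78 → 0 °C
Reagents that add atoms: triethylsilyl trifluoromethanesulfonate, CC[Si](CC)(CC)OS(=O)(=O)C(F)(F)F
Why: Silyl ether formation on a hindered tertiary alcohol needs the silyl triflate, and the lutidine buffer keeps the tertiary carbinol from ionising, so the stereocentre is untouched.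

Step 2
Reactants: 2 triethyl{[(1S)-4-methyl-1-(propan-2-yl)cyclohex-3-en-1-yl]oxy}silane
Product: 4 (3S)-6-oxo-3-(propan-2-yl)-3-(triethylsilyloxy)heptanal, via secondary ozonide 3 (not isolated)
Conditions: O3, CH2Cl2, −78 °C; then PPh3, −78 °C → rt
Reagents that add atoms: ozone, [O-][O+]=O
Why: Ozonolysis (Criegee mechanism) of the only C=C bond gives the ozonide, which triphenylphosphine reduces to the methyl ketone and the aldehyde without affecting the silyl ether or the quaternary stereocentre.

Step 3
Reactants: 4 (3S)-6-oxo-3-(propan-2-yl)-3-(triethylsilyloxy)heptanal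
Product: 6 (5R)-2-methyl-5-(propan-2-yl)-5-(triethylsilyloxy)cyclopent-1-ene-1-carbaldehyde, via β-hydroxy aldehyde 5 (not isolated)
Conditions: piperidine (0.3 equiv), AcOH (0.3 equiv), 4 Å MS, toluene, 60 °C
Reagents that add atoms: none
Why: Piperidine condenses with the aldehyde far faster than with the ketone, the enamine carbon C5 adds to the ketone carbonyl C1, and the aldol 5 (as its iminium/enamine) loses water by acid-assisted E1cB elimination to the conjugated, tetrasubstituted enal. The closest known reaction is the piperidinium acetate aldol condensation of the keto-aldehydes obtained by ozonolysis of 1-methylcyclohexene terpenes, which gives 2-methylcyclopent-1-enecarbaldehydes. The cyclopentane ring C1–C2–C3–C4–C5 closes in a 5-(enolexo)-exo-trig mode. No stereocentre is formed, since the two transient centres C1 and C5 of the aldol become sp2, and the quaternary silyloxy carbon C4 can neither epimerise nor undergo retro-aldol cleavage. The step needs closure from the aldehyde α-carbon onto the ketone (ketone-enolate closure onto the aldehyde would give an acetylcyclopentene) and loss of the C1 hydroxyl instead of the C4 oxygen; the first is secured by enamine formation at the aldehyde only, the second by the low basicity and poor leaving-group ability of the hindered silyl ether oxygen in the buffered medium.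

Step 4
Reactants: 6 (5R)-2-methyl-5-(propan-2-yl)-5-(triethylsilyloxy)cyclopent-1-ene-1-carbaldehyde; 7 allylmagnesium bromide
Product: 9 (1R,2R,5R)-2-methyl-5-(propan-2-yl)-2-(prop-2-en-1-yl)-5-(triethylsilyloxy)cyclopentane-1-carbaldehyde, via trimethylsilyl enol ether 8 (not isolated)
Conditions: CuBr·SMe2, TMSCl, THF, −78 °C; then K2CO3, MeOH, 0 °C
Reagents that add atoms: none
Why: TMSCl-accelerated conjugate addition of the Grignard-derived allylcopper reagent should build the quaternary centre C1 with the allyl group entering the α face, anti to the bulky OSiEt3 group on the neighbouring carbon C4, and methanolysis of the silyl enol ether with carbonate equilibration then sets C5 under thermodynamic control with the formyl group trans to both the isopropyl and the allyl group.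

Step 5
Reactants: 9 (1R,2R,5R)-2-methyl-5-(propan-2-yl)-2-(prop-2-en-1-yl)-5-(triethylsilyloxy)cyclopentane-1-carbaldehyde; 10 2-methylallylmagnesium chloride
Product: 11 (1S)-3-methyl-1-[(1S,2R,5R)-2-methyl-5-(propan-2-yl)-2-(prop-2-en-1-yl)-5-(triethylsilyloxy)cyclopentyl]but-3-en-1-ol
Conditions: THF, −78 °C; aq NH4Cl
Reagents that add atoms: none
Why: Grignard 1,2-addition to the aldehyde in a Felkin-type arrangement, with the carbonyl oxygen turned outward toward the C4 side and the formyl hydrogen over the ring, lets the reagent approach past the small C1 methyl group instead of the OSiEt3 group and should give the (6S) carbinol.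

Step 6
Reactants: 11 (1S)-3-methyl-1-[(1S,2R,5R)-2-methyl-5-(propan-2-yl)-2-(prop-2-en-1-yl)-5-(triethylsilyloxy)cyclopentyl]but-3-en-1-ol
Product: 12 (3R,3aS,4S,8aR)-6,8a-dimethyl-3-(propan-2-yl)-3-(triethylsilyloxy)-1,2,3,3a,4,5,8,8a-octahydroazulen-4-ol
Conditions: Grubbs II (5 mol %), CH2Cl2 (5 mM), 40 °C
Reagents that add atoms: none
Why: Ring-closing metathesis, in which the ruthenium carbene loads on the monosubstituted allyl alkene and closes onto the 1,1-disubstituted methallyl alkene with loss of ethylene, forms the seven-membered ring with the trisubstituted C8=C9 bond and touches no stereocentre.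

Step 7
Reactants: 12 (3R,3aS,4S,8aR)-6,8a-dimethyl-3-(propan-2-yl)-3-(triethylsilyloxy)-1,2,3,3a,4,5,8,8a-octahydroazulen-4-ol
Product: 13 8α,9α-epoxide of 12, (1R,4R,5S,6S,8R,9S)-8,9-epoxy-4-(triethylsilyloxy)daucan-6-ol
Conditions: VO(acac)2 (5 mol %), t-BuOOH, toluene, 0 °C → rt
Reagents that add atoms: tert-butyl hydroperoxide, CC(C)(C)OO
Why: Vanadium-catalysed hydroxyl-directed epoxidation of the homoallylic alcohol delivers oxygen from the 6α-alkoxide-bound peroxide to the α face of C8=C9, which is also the face remote from the C1 methyl group, and so sets C8 and C9.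

Step 8
Reactants: 13 (1R,4R,5S,6S,8R,9S)-8,9-epoxy-4-(triethylsilyloxy)daucan-6-ol; 14 4-(benzyloxy)benzoyl chloride
Product: 15 (1R,4R,5S,6S,8R,9S)-8,9-epoxy-4-(triethylsilyloxy)daucan-6-yl 4-(benzyloxy)benzoate
Conditions: Et3N, DMAP, CH2Cl2, 0 °C → rt
Reagents that add atoms: none
Why: DMAP-catalysed acyl transfer to the only free hydroxyl group forms the C6 ester with retention, and the epoxide and the silyl ether are inert to the mildly basic medium.

Step 9
Reactants: 15 (1R,4R,5S,6S,8R,9S)-8,9-epoxy-4-(triethylsilyloxy)daucan-6-yl 4-(benzyloxy)benzoate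
Product: 16 (3R,3aS,4S,6S,7S,8aR)-6,7-dihydroxy-6,8a-dimethyl-3-(propan-2-yl)-3-(triethylsilyloxy)decahydroazulen-4-yl 4-(benzyloxy)benzoate
Conditions: HClO4 (cat., aq), THF–H2O, 0 °C
Reagents that add atoms: water, O
Why: Acid-catalysed epoxide hydrolysis should proceed by attack of water on the protonated oxirane at the tertiary carbon C8 from the β face with inversion and retention at C9, giving the 8β,9α trans-diol, while the α-oriented ester cannot participate on the β face and the silylated O4 cannot add across the ring.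

Step 10
Reactants: 16 (3R,3aS,4S,6S,7S,8aR)-6,7-dihydroxy-6,8a-dimethyl-3-(propan-2-yl)-3-(triethylsilyloxy)decahydroazulen-4-yl 4-(benzyloxy)benzoate
Product: 17 (3R,3aS,4S,6S,7S,8aR)-3,6,7-trihydroxy-6,8a-dimethyl-3-(propan-2-yl)decahydroazulen-4-yl 4-(benzyloxy)benzoate
Conditions: HF·pyridine, pyridine, THF, 0 °C → rt
Reagents that add atoms: none
Why: Fluoride-mediated cleavage of the Si–O bond, driven by Si–F bond formation under buffered conditions, frees the tertiary C4 hydroxyl without touching the aryl ester, the diol or the benzyl ether.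

Step 11
Reactants: 17 (3R,3aS,4S,6S,7S,8aR)-3,6,7-trihydroxy-6,8a-dimethyl-3-(propan-2-yl)decahydroazulen-4-yl 4-(benzyloxy)benzoate
Product: 18 (3R,3aS,4S,6S,7S,8aR)-3,6,7-trihydroxy-6,8a-dimethyl-3-(propan-2-yl)decahydroazulen-4-yl 4-hydroxybenzoate
Conditions: H2 (1 atm), 10% Pd/C, EtOAc, rt
Reagents that add atoms: none
Why: Catalytic hydrogenolysis cleaves the benzylic C–O bond of the aryl benzyl ether, and since no alkene remains and the C6 ester C–O bond is not benzylic, only the phenol is unmasked.

**Compound list**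

1 | (S)-(+)-terpinen-4-ol, (1S)-4-methyl-1-(propan-2-yl)cyclohex-3-en-1-ol | CC(C)[C@]1(O)CCC(C)=CC1 | starting material
2 | triethyl{[(1S)-4-methyl-1-(propan-2-yl)cyclohex-3-en-1-yl]oxy}silane | CC(C)[C@]1(O[Si](CC)(CC)CC)CCC(C)=CC1 | intermediate
3 | secondary ozonide of 2, 1-methyl-4-(propan-2-yl)-4-(triethylsilyloxy)-7,8,9-trioxabicyclo[4.2.1]nonane, carbinol centre as in 2, mixture at the bridgeheads | CC(C)[C@]1(O[Si](CC)(CC)CC)CCC2(C)OOC(C1)O2 | intermediate
4 | (3S)-6-oxo-3-(propan-2-yl)-3-(triethylsilyloxy)heptanal | CC(C)[C@](CC=O)(O[Si](CC)(CC)CC)CCC(C)=O | intermediate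
5 | (5R)-2-hydroxy-2-methyl-5-(propan-2-yl)-5-(triethylsilyloxy)cyclopentane-1-carbaldehyde, mixture at C1 and C2 | CC(C)[C@]1(O[Si](CC)(CC)CC)CCC(C)(O)C1C=O | intermediate
6 | (5R)-2-methyl-5-(propan-2-yl)-5-(triethylsilyloxy)cyclopent-1-ene-1-carbaldehyde | CC(C)[C@]1(O[Si](CC)(CC)CC)CCC(C)=C1C=O | intermediate
7 | allylmagnesium bromide | C=CC[Mg]Br | starting material
8 | {[(2R,5R)-2-methyl-5-(propan-2-yl)-2-(prop-2-en-1-yl)-5-(triethylsilyloxy)cyclopentylidene]methoxy}trimethylsilane, E/Z mixture | CC(C)[C@]1(O[Si](CC)(CC)CC)CC[C@](C)(CC=C)C1=CO[Si](C)(C)C | intermediate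
9 | (1R,2R,5R)-2-methyl-5-(propan-2-yl)-2-(prop-2-en-1-yl)-5-(triethylsilyloxy)cyclopentane-1-carbaldehyde (formyl cis to OSiEt3 and to CH3) | CC(C)[C@]1(O[Si](CC)(CC)CC)CC[C@](C)(CC=C)[C@H]1C=O | intermediate
10 | 2-methylallylmagnesium chloride | CC(=C)C[Mg]Cl | starting material
11 | (1S)-3-methyl-1-[(1S,2R,5R)-2-methyl-5-(propan-2-yl)-2-(prop-2-en-1-yl)-5-(triethylsilyloxy)cyclopentyl]but-3-en-1-ol | CC(C)[C@]1(O[Si](CC)(CC)CC)CC[C@](C)(CC=C)[C@H]1[C@@H](O)CC(C)=C | intermediate
12 | (3R,3aS,4S,8aR)-6,8a-dimethyl-3-(propan-2-yl)-3-(triethylsilyloxy)-1,2,3,3a,4,5,8,8a-octahydroazulen-4-ol (trans-fused, 6-OH α) | CC(C)[C@]1(O[Si](CC)(CC)CC)CC[C@]2(C)CC=C(C)C[C@H](O)[C@H]21 | intermediate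
13 | (1R,4R,5S,6S,8R,9S)-8,9-epoxy-4-(triethylsilyloxy)daucan-6-ol, oxirane oxygen α (cis to 6-OH, trans to the C1 methyl) | CC(C)[C@]1(O[Si](CC)(CC)CC)CC[C@]2(C)C[C@@H]3O[C@]3(C)C[C@H](O)[C@H]21 | intermediate
14 | 4-(benzyloxy)benzoyl chloride | O=C(Cl)c1ccc(OCc2ccccc2)cc1 | starting material
15 | (1R,4R,5S,6S,8R,9S)-8,9-epoxy-4-(triethylsilyloxy)daucan-6-yl 4-(benzyloxy)benzoate | CC(C)[C@]1(O[Si](CC)(CC)CC)CC[C@]2(C)C[C@@H]3O[C@]3(C)C[C@H](OC(=O)c3ccc(OCc4ccccc4)cc3)[C@H]21 | intermediate
16 | (3R,3aS,4S,6S,7S,8aR)-6,7-dihydroxy-6,8a-dimethyl-3-(propan-2-yl)-3-(triethylsilyloxy)decahydroazulen-4-yl 4-(benzyloxy)benzoate | CC(C)[C@]1(O[Si](CC)(CC)CC)CC[C@]2(C)C[C@H](O)[C@@](C)(O)C[C@H](OC(=O)c3ccc(OCc4ccccc4)cc3)[C@H]21 | intermediate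
17 | (3R,3aS,4S,6S,7S,8aR)-3,6,7-trihydroxy-6,8a-dimethyl-3-(propan-2-yl)decahydroazulen-4-yl 4-(benzyloxy)benzoate | CC(C)[C@]1(O)CC[C@]2(C)C[C@H](O)[C@@](C)(O)C[C@H](OC(=O)c3ccc(OCc4ccccc4)cc3)[C@H]21 | intermediate
18 | (3R,3aS,4S,6S,7S,8aR)-3,6,7-trihydroxy-6,8a-dimethyl-3-(propan-2-yl)decahydroazulen-4-yl 4-hydroxybenzoate (CNP0197754.1) | CC(C)[C@]1(O)CC[C@]2(C)C[C@H](O)[C@@](C)(O)C[C@H](OC(=O)c3ccc(O)cc3)[C@H]21 | target

**Step count**

Total: 11 steps. Longest linear sequence: 11 steps from 1.

**Steps most likely to fail**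

Step 4. The allyl nucleophile may attack the formyl carbon (1,2-addition) instead of the fully substituted β-carbon C1, and the facial preference at C1 may be low or reversed because the isopropyl group competes with the silyloxy group in shielding. The fallback sets out from 6 and turns 1,2-addition into the wanted bond. Reagent-controlled allylboration of the enal, with the antipode of B-allyldiisopinocampheylborane that gives the (S)-carbinol, should furnish (1S)-1-[(5R)-2-methyl-5-(propan-2-yl)-5-(triethylsilyloxy)cyclopent-1-en-1-yl]but-3-en-1-ol F1. Its potassium alkoxide (KH, 18-crown-6, THF, 0 °C → rt) should undergo anionic oxy-Cope rearrangement. Allylic 1,3-strain with the C1 methyl group keeps the carbinol hydrogen in the alkene plane and the oxido group outward, so the allyl terminus should be delivered to the α face of C1, the C6 centre relaying its configuration to C1. Protonation of the resulting aldehyde enolate and carbonate equilibration at C5 return the route to 9.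

Step 5. Facial discrimination at the formyl group may be poor, since the two flanking quaternary carbons permit several reactive rotamers, and the C6 epimer may form in quantity. The fallback sets out from 9 and sets C6 by reagent-controlled hydride delivery. The Grignard addition is run without regard to selectivity, giving 11 together with its C6 epimer, (1R)-3-methyl-1-[(1S,2R,5R)-2-methyl-5-(propan-2-yl)-2-(prop-2-en-1-yl)-5-(triethylsilyloxy)cyclopentyl]but-3-en-1-ol F2. The mixture is oxidised with Dess–Martin periodinane (NaHCO3, CH2Cl2) to the β,γ-unsaturated ketone 3-methyl-1-[(1R,2R,5R)-2-methyl-5-(propan-2-yl)-2-(prop-2-en-1-yl)-5-(triethylsilyloxy)cyclopentyl]but-3-en-1-one F3. Corey–Bakshi–Shibata reduction with (R)-Me-CBS and catecholborane (toluene, −78 °C), the cyclopentyl group acting as the large substituent, should then give the (6S) alcohol, and the route is rejoined at 11.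

Step 3. The enamine may expel the C4 silyloxy group (β-elimination) before or after ring closure, or the aldol may dehydrate toward C4 or stall. The fallback sets out from 4 and separates bond formation from elimination. Amino-acid catalysis (L-proline, DMSO, rt) is used to stop at the aldol addition stage and isolate the β-hydroxy aldehyde 5. Its only free hydroxyl group is then activated with MsCl/Et3N (CH2Cl2, 0 °C → rt) as 2-formyl-1-methyl-3-(propan-2-yl)-3-(triethylsilyloxy)cyclopentyl methanesulfonate F4, which should eliminate in the same flask by E1cB toward C5. The leaving group is now fixed on C1, and the route is rejoined at 6.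

**Further compounds**

F1 | step 4 | (1S)-1-[(5R)-2-methyl-5-(propan-2-yl)-5-(triethylsilyloxy)cyclopent-1-en-1-yl]but-3-en-1-ol | CC(C)[C@]1(O[Si](CC)(CC)CC)CCC(C)=C1[C@@H](O)CC=C
F2 | step 5 | (1R)-3-methyl-1-[(1S,2R,5R)-2-methyl-5-(propan-2-yl)-2-(prop-2-en-1-yl)-5-(triethylsilyloxy)cyclopentyl]but-3-en-1-ol | CC(C)[C@]1(O[Si](CC)(CC)CC)CC[C@](C)(CC=C)[C@H]1[C@H](O)CC(C)=C
F3 | step 5 | 3-methyl-1-[(1R,2R,5R)-2-methyl-5-(propan-2-yl)-2-(prop-2-en-1-yl)-5-(triethylsilyloxy)cyclopentyl]but-3-en-1-one | CC(C)[C@]1(O[Si](CC)(CC)CC)CC[C@](C)(CC=C)[C@H]1C(=O)CC(C)=C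
F4 | step 3 | 2-formyl-1-methyl-3-(propan-2-yl)-3-(triethylsilyloxy)cyclopentyl methanesulfonate, carbinol centre as in 4, mixture at C1 and C2 | CC(C)[C@]1(O[Si](CC)(CC)CC)CCC(C)(OS(C)(=O)=O)C1C=O
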